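**Retrosynthetic overview**
1. Radermachol is read as 2-(2-methylprop-1-enyl)naphtho[1,2-b]furan-5-ol whose C3 and C4 are bridged by an o-phthaloyl unit (seven-membered ring); its hydroxy ketone is an enolised β-diketone.
2. Enabling feature: the central carbocycle (C3a, C4, C5, C5a, C9a, C9b) carries oxygen on C5 and on C9b, the two para carbons bonded to the unsubstituted benzo ring C5a–C9a. This 1,4-dioxygenated naphthalene ring is the ring-opened form of a 2-oxyfuran/benzyne cycloadduct.
3. Key disconnection: C5–C5a and C9a–C9b, giving benzyne and a 4-alkynyl-2-silyloxyfuran (Diels–Alder reaction, then opening of the oxygen bridge). The furan ring oxygen becomes the naphthol OH that later closes the target furan; the silyloxy oxygen becomes the target hydroxyl.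
4. After the key step: furan ring and C3-aroyl group together by carbonylative oxypalladation of the 2-alkynyl-1-naphthol with tert-butyl 2-iodobenzoate and CO; seven-membered ring by Friedel–Crafts acylation at C4; desilylation.
5. Before the key step: enyne by Negishi ethynylation, Sonogashira coupling with 4-bromofuran-2(5H)-one, silylation. Ring order: oxygenated benzenoid ring (benzo ring delivered by benzyne), then furan, then seven-membered ring.

Key step: step 4

Remark on the chemistry: the hydroxy ketone of the target is a hydrogen-bonded enolised β-diketone. The 5-hydroxynaphthofuran form delivered by the route and the drawn form (enol on the seven-membered ring) are rapidly exchanging tautomers of one compound; the drawn SMILES is used for the target. Compounds 1, 2 (THF solution), 5, 8 and 12 are taken as commercial.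

Step 1
Reactants: 1 1-bromo-2-methylprop-1-ene; 2 ethynylmagnesium bromide
Product: 4 4-methylpent-3-en-1-yne, via ethynylzinc bromide 3 (not isolated)
Conditions: 2, ZnBr2, THF, 0 °C; then 1, Pd(PPh3)4 (3 mol %), rt; product distilled and used as a THF solution
Reagents that add atoms: none
Why: Negishi coupling: transmetalation of the Grignard reagent to ethynylzinc bromide 3 and cross-coupling with the alkenyl bromide under zerovalent palladium catalysis should give the terminal enyne, the zinc acetylide being too weakly basic to metalate the product and cause double coupling.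

Step 2
Reactants: 4 4-methylpent-3-en-1-yne; 5 4-bromofuran-2(5H)-one
Product: 6 4-(4-methylpent-3-en-1-yn-1-yl)furan-2(5H)-one
Conditions: PdCl2(PPh3)2 (3 mol %), CuI (6 mol %), i-Pr2NEt, THF, 0 °C → rt, argon
Reagents that add atoms: none
Why: Sonogashira coupling: the β-bromobutenolide is a vinylogous acyl bromide that undergoes rapid oxidative addition to zerovalent palladium at or below room temperature, and the hindered amine base does not add to it.

Step 3
Reactants: 6 4-(4-methylpent-3-en-1-yn-1-yl)furan-2(5H)-one
Product: 7 triisopropyl{[4-(4-methylpent-3-en-1-yn-1-yl)furan-2-yl]oxy}silane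
Conditions: TIPSOTf, Et3N, CH2Cl2, 0 °C
Reagents that add atoms: triisopropylsilyl trifluoromethanesulfonate, CC(C)[Si](OS(=O)(=O)C(F)(F)F)(C(C)C)C(C)C
Why: Soft enolisation: O-silylation of the lactone carbonyl and γ-deprotonation by Et3N should give the aromatic 2-silyloxyfuran, the standard conversion of furan-2(5H)-ones into 2-silyloxyfurans.

Step 4
Reactants: 7 triisopropyl{[4-(4-methylpent-3-en-1-yn-1-yl)furan-2-yl]oxy}silane; 8 2-iodophenyl trifluoromethanesulfonate
Product: 11 2-(4-methylpent-3-en-1-yn-1-yl)-4-[(triisopropylsilyl)oxy]naphthalen-1-ol, via benzyne 9 (not isolated), via oxa-bridged cycloadduct 10 (not isolated)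
Conditions: n-BuLi added to 7 + 8, Et2O, −78 °C → rt; then PPTS (cat.), CH2Cl2, rt
Reagents that add atoms: none
Why: Iodine–lithium exchange on 8 and loss of lithium triflate give benzyne 9, which adds across C2 and C5 of the electron-rich 2-silyloxyfuran 7 in a concerted suprafacial [4+2] cycloaddition, forming both new C–C bonds at once and closing the six-membered carbocycle as the oxa-bridged 1,4-dihydro-1,4-epoxynaphthalene 10. On mild acid the bridging C–O bond at the silyloxy-bearing bridgehead ionises to a silyloxy-stabilised cation and loss of the other bridgehead proton aromatises the ring, so the furan ring oxygen ends as the free 1-OH next to the alkyne and the silyloxy oxygen as the protected 4-O. The closest known reaction type is the cycloaddition–ring opening of arynes with 2-alkoxyfurans and 2-silyloxyfurans to 4-oxygenated 1-naphthols. The two bridgehead stereocentres of 10 are held cis by the bicycle (racemic) and both are destroyed on aromatisation, so no stereocontrol is needed. The step needs chemoselectivity for the furan diene over ene or [2+2] reaction at the enyne, which the high-lying HOMO of the silyloxyfuran and the low temperature should secure, and a single direction of bridge opening, which is secured because only the acetal-type bridgehead can ionise; benzyne is symmetrical, so no regiochemical question arises.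

Step 5
Reactants: 11 2-(4-methylpent-3-en-1-yn-1-yl)-4-[(triisopropylsilyl)oxy]naphthalen-1-ol; 12 tert-butyl 2-iodobenzoate
Product: 13 tert-butyl 2-{2-(2-methylprop-1-en-1-yl)-5-[(triisopropylsilyl)oxy]naphtho[1,2-b]furan-3-carbonyl}benzoate
Conditions: Pd(PPh3)4 (5 mol %), K2CO3, CO (1 atm), MeCN, 45 °C
Reagents that add atoms: carbon monoxide, [C-]#[O+]
Why: Carbonylative heteroannulation of a 2-alkynylphenol with an aryl iodide: oxidative addition to zerovalent palladium and CO insertion give an aroyl complex of divalent palladium that activates the alkyne for anti 5-endo-dig attack of the naphthoxide oxygen, and reductive elimination forms the C3–acyl bond, so the furan ring and its 3-aroyl group are installed together.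

Step 6
Reactants: 13 tert-butyl 2-{2-(2-methylprop-1-en-1-yl)-5-[(triisopropylsilyl)oxy]naphtho[1,2-b]furan-3-carbonyl}benzoate
Product: 15 radermachol O-triisopropylsilyl ether, via keto acid 14 (not isolated)
Conditions: TFA/CH2Cl2 (1:2), 0 °C → rt; then (CF3CO)2O, rt; aqueous NaHCO3 work-up
Reagents that add atoms: none
Why: Acidolysis of the tert-butyl ester releases acid 14, whose mixed trifluoroacetic anhydride acylates C4 in an intramolecular Friedel–Crafts reaction (the only nucleophilic position within reach, ortho to the silyloxy group), closing the seven-membered ring; the 3-acyl-2-alkenylfuran is a deactivated push–pull dienone and should tolerate the acid, and any silyl loss here is harmless because step 7 removes the group.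

Step 7
Reactants: 15 radermachol O-triisopropylsilyl ether
Product: 16 radermachol
Conditions: Bu4NF, AcOH, THF, 0 °C
Reagents that add atoms: none
Why: Fluoride cleaves the aryl silyl ether (buffered with AcOH so that the acidic product is not exposed to strong base), releasing the hydrogen-bonded enolised β-diketone radermachol.

**Compound list**
1 | 1-bromo-2-methylprop-1-ene | CC(C)=CBr | starting material
2 | ethynylmagnesium bromide | C#C[Mg]Br | starting material
3 | ethynylzinc bromide | C#C[Zn]Br | intermediate
4 | 4-methylpent-3-en-1-yne | C#CC=C(C)C | intermediate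
5 | 4-bromofuran-2(5H)-one | O=C1C=C(Br)CO1 | starting material
6 | 4-(4-methylpent-3-en-1-yn-1-yl)furan-2(5H)-one | CC(C)=CC#CC1=CC(=O)OC1 | intermediate
7 | triisopropyl{[4-(4-methylpent-3-en-1-yn-1-yl)furan-2-yl]oxy}silane | CC(C)=CC#Cc1coc(O[Si](C(C)C)(C(C)C)C(C)C)c1 | intermediate
8 | 2-iodophenyl trifluoromethanesulfonate | O=S(=O)(Oc1ccccc1I)C(F)(F)F | starting material
9 | benzyne (1,2-didehydrobenzene) | C1#CC=CC=C1 | intermediate
10 | 3-(4-methylpent-3-en-1-yn-1-yl)-1-[(triisopropylsilyl)oxy]-1,4-dihydro-1,4-epoxynaphthalene (racemic, one enantiomer drawn; bridge necessarily cis) | CC(C)=CC#CC1=C[C@]2(O[Si](C(C)C)(C(C)C)C(C)C)O[C@H]1c1ccccc12 | intermediate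
11 | 2-(4-methylpent-3-en-1-yn-1-yl)-4-[(triisopropylsilyl)oxy]naphthalen-1-ol | CC(C)=CC#Cc1cc(O[Si](C(C)C)(C(C)C)C(C)C)c2ccccc2c1O | intermediate
12 | tert-butyl 2-iodobenzoate | CC(C)(C)OC(=O)c1ccccc1I | starting material
13 | tert-butyl 2-{2-(2-methylprop-1-en-1-yl)-5-[(triisopropylsilyl)oxy]naphtho[1,2-b]furan-3-carbonyl}benzoate | CC(C)=Cc1oc2c(c1C(=O)c1ccccc1C(=O)OC(C)(C)C)cc(O[Si](C(C)C)(C(C)C)C(C)C)c1ccccc12 | intermediate
14 | 2-{2-(2-methylprop-1-en-1-yl)-5-[(triisopropylsilyl)oxy]naphtho[1,2-b]furan-3-carbonyl}benzoic acid | CC(C)=Cc1oc2c(c1C(=O)c1ccccc1C(=O)O)cc(O[Si](C(C)C)(C(C)C)C(C)C)c1ccccc12 | intermediate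
15 | radermachol O-triisopropylsilyl ether (2-(2-methylprop-1-en-1-yl)naphtho[1,2-b]furan with C3 and C4 joined through C(=O)–C6H4–C(=O), silyloxy group on C5) | CC(C)=Cc1oc2c3c1C(=O)c1ccccc1C(=O)c3c(O[Si](C(C)C)(C(C)C)C(C)C)c1ccccc12 | intermediate
16 | radermachol | CC(C)=Cc1oc2c3c(c(O)c4ccccc4c(=O)c13)C(=O)c1ccccc1-2 | target

**Summary**
Total step count: 7. Longest linear sequence: 7 steps (1 and 2 to 16).

Steps most likely to fail:

1. Step 4. The silyloxyfuran may attack benzyne as a vinylogous nucleophile instead of as a diene, the silyl group may be lost from the oxocarbenium ion during bridge opening, or benzyne may undergo an ene reaction with the allylic methyl groups. Fallback, setting out from 4 and returning at 11: Sonogashira coupling of 4 with commercial 2-bromonaphthalene-1,4-dione (PdCl2(PPh3)2, CuI, Et3N, THF) should give 2-(4-methylpent-3-en-1-yn-1-yl)naphthalene-1,4-dione F1. Reduction with aqueous Na2S2O4 gives 2-(4-methylpent-3-en-1-yn-1-yl)naphthalene-1,4-diol F2. Silylation with TIPSCl and imidazole at the less hindered 4-hydroxyl (the 1-hydroxyl is flanked by the alkyne) gives 11.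

2. Step 5. CO insertion may lose to direct reductive elimination (3-arylation), to protodepalladation after cyclisation (plain cycloisomerisation), or to O-aroylation of the naphthoxide. Fallback, setting out from 11 and returning at 14: iodocyclisation (I2, NaHCO3, MeCN) should give 3-iodo-2-(2-methylprop-1-en-1-yl)-5-[(triisopropylsilyl)oxy]naphtho[1,2-b]furan F3. Iodine–magnesium exchange (i-PrMgCl·LiCl, THF, −40 °C) gives [2-(2-methylprop-1-en-1-yl)-5-[(triisopropylsilyl)oxy]naphtho[1,2-b]furan-3-yl]magnesium chloride F4. F4 opens phthalic anhydride to the keto acid 14 after acidic work-up, and 14 is cyclised with (CF3CO)2O as in the second half of step 6.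

3. Step 6. The alkenylfuran may degrade by cationic oligomerisation, the released tert-butyl cation may alkylate the arene, the activated keto acid may react intermolecularly at its ketone carbon, or early desilylation may lower the nucleophilicity of C4. Fallback, setting out from 11 and returning at 16, with the last C–C bond made at the alcohol oxidation level under non-acidic conditions: the carbonylative heteroannulation of step 5 is run with 2-iodobenzaldehyde to give 2-{2-(2-methylprop-1-en-1-yl)-5-[(triisopropylsilyl)oxy]naphtho[1,2-b]furan-3-carbonyl}benzaldehyde F5. Bu4NF in THF gives 2-[5-hydroxy-2-(2-methylprop-1-en-1-yl)naphtho[1,2-b]furan-3-carbonyl]benzaldehyde F6. The naphthoxide of F6 adds through C4 to the aldehyde (ortho-hydroxyalkylation) to close the seven-membered ring as the racemic carbinol, C4-(hydroxymethine)-bridged dihydroradermachol F7. Oxidation with MnO2 in CH2Cl2 gives 16.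

**Further compounds**
F1 | step 4 | 2-(4-methylpent-3-en-1-yn-1-yl)naphthalene-1,4-dione | CC(C)=CC#CC1=CC(=O)c2ccccc2C1=O
F2 | step 4 | 2-(4-methylpent-3-en-1-yn-1-yl)naphthalene-1,4-diol | CC(C)=CC#Cc1cc(O)c2ccccc2c1O
F3 | step 5 | 3-iodo-2-(2-methylprop-1-en-1-yl)-5-[(triisopropylsilyl)oxy]naphtho[1,2-b]furan | CC(C)=Cc1oc2c(c1I)cc(O[Si](C(C)C)(C(C)C)C(C)C)c1ccccc12
F4 | step 5 | [2-(2-methylprop-1-en-1-yl)-5-[(triisopropylsilyl)oxy]naphtho[1,2-b]furan-3-yl]magnesium chloride | CC(C)=Cc1oc2c(c1[Mg]Cl)cc(O[Si](C(C)C)(C(C)C)C(C)C)c1ccccc12
F5 | step 6 | 2-{2-(2-methylprop-1-en-1-yl)-5-[(triisopropylsilyl)oxy]naphtho[1,2-b]furan-3-carbonyl}benzaldehyde | CC(C)=Cc1oc2c(c1C(=O)c1ccccc1C=O)cc(O[Si](C(C)C)(C(C)C)C(C)C)c1ccccc12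
F6 | step 6 | 2-[5-hydroxy-2-(2-methylprop-1-en-1-yl)naphtho[1,2-b]furan-3-carbonyl]benzaldehyde | CC(C)=Cc1oc2c(c1C(=O)c1ccccc1C=O)cc(O)c1ccccc12
F7 | step 6 | seven-membered carbinol (dihydroradermachol: C3–C(=O)–C6H4–CH(OH)–C4 bridge, 5-OH; racemic, one enantiomer drawn) | CC(C)=Cc1oc2c3c1C(=O)c1ccccc1[C@H](O)c3c(O)c1ccccc12
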